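Remark on conventions: ring atoms are numbered C1 (carbinol carbon carrying C7), C2 (OBz), C3=C4, C5 (OBz), C6 (OH). Read from the SMILES, the target is (1R,2R,5R,6S), with C7, O2 and O6 on one ring face and O1 and O5 on the other. Open-chain and lactone intermediates keep L-gulonic acid locants; sugar C1, C2, C3, C4, C5, C6 become ring C7, C1, C6, C5, C4, C3.

## Analysis of the target

The target 26 is a single cyclohexene (C1–C6, alkene C3=C4) whose tertiary carbinol carbon C1 carries the benzoyloxymethyl carbon C7; O2, O5 and O7 are benzoates, O1 and O6 are free hydroxyls. The four stereocentres C1, C2, C5 and C6 are arranged so that every vicinal oxygen pair (O1/O2, O1/O6, O5/O6) is trans and O2/O5 are trans across the alkene. Both secondary benzoates are allylic and each free hydroxyl has an ester on a neighbouring carbon, so ionisation and acyl migration threaten under Lewis-acidic or basic conditions; the closing steps must be cold and non-basic. The hard parts are the fully substituted C1, flanked on both sides by oxygenated stereocentres, and the sorting of five oxygens into three esters and two alcohols when only O1 differs in kind. The strategy rests on the chain C7–C1–C2–C3=C4: C7 is at a level a carboxyl group can deliver, C1 is bonded to oxygenated C2, and the alkene starts one atom further on. That is the γ,δ-unsaturated acid an ester enolate Claisen shift leaves when the ester oxygen sat on C4. The two atoms that close the ring on the other side, C6 and C5, carry a trans pair of oxygens and, with C4, map onto C3, C4 and C5 of the carbohydrate lactone 1.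

## Retrosynthetic reasoning

26 from 25. The two free hydroxyls are uncovered last, by cleaving the two methoxymethyl acetals of 25. Hydroxyl groups next to benzoates then exist only in the final, non-basic operation, and O6 stays blocked while its secondary neighbours are acylated.

25 from 23 and 24, and 23 back to 19. The three benzoyl C–O bonds are cut to triol 23 and benzoyl chloride 24. C7 is traced from the primary alcohol of 23 to the ester of 22 and 21 and to the carboxyl of 19. The two 4-methoxybenzyl ethers are removed at the ester stage (21 to 22), where no free hydroxyl or carboxyl sits next to them to trap the benzylic cation as a cyclic acetal.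

19 from 16 (key disconnection). The C1–C2 bond is cut and the C4–O bond to the carboxyl oxygen is restored, turning the carbocycle into the six-membered lactone 16 that carries an E 2-alkoxyvinyl group on C4. C1–C2 is the one ring bond whose formation creates the quaternary centre and its oxygenated neighbour together, and its retron is already written into the C7–C1–C2–C3=C4 chain. The gain is that C1 and C2 are derived from the stereocentre at C4 and from an alkene geometry, both of which can be secured beforehand. The forward reaction must trap the lactone enolate as ketene acetal 17 faster than the β-alkoxy group leaves, and must run the shift through a boat to silyl ester 18.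

16 from 14 and 15, and 14 from 12 and 13. The enol ether C2–O bond is cut to the E alkenylboronate 14 and alcohol 15. An alkoxymethylene Wittig reaction was not used, because it gives E/Z mixtures and needs a basic ylide next to an epimerisable centre. The C3=C2 double bond is then cut to aldehyde 12 and the one-carbon boron reagent 13. The forward pair of reactions must give the E geometry specifically, because a Z alkene would invert C2, and must not touch sugar C5.

12 from 11, and 11 from 9 through 10. The aldehyde comes from the primary alcohol of 11. The lactone C–O bond of 11 is cut to the 5,6-diol ester 10, which comes from acetonide 9. Lactonisation can only engage O5, since O4 is etherified and O6 would need a seven-membered ring, so the lactone is also the protecting group of O5.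

9 back to 1. The ether and ester C–O bonds of 9 lead to carboxylate 7 and chloride 8. Carboxylate 7 is the opened form of γ-lactone 5 after addition of 6, which is how O4 becomes available. Lactone 5 arises from 3 and 4, and 3 from 1 and 2. The pool compound 1 supplies C5, C6 and the controlling centre C4 with the correct configuration; its C2 configuration is irrelevant.

## Alternatives that were turned down

Alternative 1: The C6–O bond and a provisional C5–O bond are made by desymmetrising the achiral dienol A1, a cyclohexa-2,5-dien-1-ol that carries a hydroxymethyl group and a triethylsilyl ether at C1 and whose two ring alkenes are enantiotopic. In the forward key step VO(OiPr)3 A2, a chiral bis-hydroxamic acid ligand and the oxidant tert-butyl hydroperoxide A3 would epoxidise one alkene on the face of the C7 hydroxyl. This gives epoxy alcohol A4 and makes C1, C5 and C6 stereogenic at once. In its favour are an aromatic feedstock, catalytic asymmetric induction and very few protecting groups; on step count to the first stereodefined ring it is clearly stronger than the chosen route. Against it, the directing hydroxyl is homoallylic to both alkenes and the catalyst must distinguish them across a quaternary carbon, so enantiotopic selection rests on ligand control alone. The oxirane oxygen at C5 must later be moved or replaced. The C2 and C5 oxygens, trans to each other across a C3=C4 alkene that does not yet exist, must then be installed by diene chemistry with only the ring as control. The chosen route is longer but takes C5 and C6 from the chiral pool and derives C1 and C2 from them in one stereospecific event.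

Alternative 2: The C4–C5 bond is cut, opening the ring to the acyclic Z iodoalkene aldehyde A5. In the forward key step CrCl2 A6 with catalytic NiCl2 A7, a Nozaki–Hiyama–Kishi reaction, would convert the C4–I bond into an alkenyl–chromium bond at trivalent chromium that adds to the C5 aldehyde. This closes the ring 6-exo-trig to cyclohexenol A8 and creates C5. In its favour the reaction is chemoselective and tolerates esters, the Z geometry guarantees the ring alkene, and A8 is two steps from the target; on late-stage economy it is as strong as or stronger than the chosen route. Against it, the key step creates only C5, with a facial selectivity that depends on the neighbouring silyloxy group at C6. The difficult triad C6–C1–C2 with the quaternary carbinol must already be present in A5, and the key step does nothing to build it. A5 is also a β-hydroxy aldehyde with benzoates next to a free tertiary hydroxyl, and so is open to retro-aldol cleavage and acyl migration. The chosen strategy uses its ring-forming step to make that quaternary centre.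

Alternative 3: The C1–C7 and C7–O bonds are made on ketone A9, the bis-acetonide mono-4-methoxybenzyl ether of a C2-symmetric chiral-pool cyclitol. In the forward key step dimethylsulfonium methylide A10 would add to the C1 carbonyl and close the oxirane 3-exo-tet to spiro-epoxide A11, with C7 axial and O1 equatorial. In its favour all ring stereocentres are bought, no ring has to be formed, and opening the epoxide with benzoate would give C7–OBz and the free O1 directly; in reliability of the individual reactions it is stronger than the chosen route. Against it, the cyclitol carries six ring oxygens where the target needs four. O3 and O4 sit in two different acetonides and must be freed, differentiated from O2 and O5 and removed reductively to form C3=C4, which costs many protecting-group steps and discards two stereocentres. The face taken by the ylide on a ketone held between a cis-fused acetonide and an ether is also not secured by the design. The chosen route carries no superfluous oxygen and makes the alkene in the same step as the ring.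

Key step: step 9

## Route

Step 1
Reactants: 1 L-gulono-1,4-lactone; 2 2-methoxypropene
Product: 3 5,6-O-isopropylidene-L-gulono-1,4-lactone
Conditions: 2 (1.3 equiv), TsOH·H2O (cat.), DMF, 0 °C → rt
Reagents that add atoms: 2-methoxypropene, COC(C)=C
Why: Kinetic acid-catalysed acetalisation: primary O6 adds to the protonated enol ether and O5 closes the dioxolane faster than the less nucleophilic cis-2,3-diol next to the lactone carbonyl reacts; no stereocentre is touched.

Step 2
Reactants: 3 5,6-O-isopropylidene-L-gulono-1,4-lactone; 4 chloromethyl methyl ether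
Product: 5 5,6-O-isopropylidene-2,3-di-O-(methoxymethyl)-L-gulono-1,4-lactone
Conditions: 4 (5 equiv), iPr2NEt (6 equiv), Bu4NI (cat.), CH2Cl2, 0 → 40 °C
Reagents that add atoms: chloromethyl methyl ether, COCCl
Why: Williamson-type etherification of both lactone hydroxyls by the α-chloro ether under a hindered amine base that is too weak to enolise the lactone, so O3 is not lost by β-elimination. Two separate acetal ethers are used instead of one cyclic acetal because O1 and O6 of the target end up trans and must not be tied together in step 9.

Step 3
Reactants: 5 5,6-O-isopropylidene-2,3-di-O-(methoxymethyl)-L-gulono-1,4-lactone; 6 sodium hydroxide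
Product: 7 sodium 5,6-O-isopropylidene-2,3-di-O-(methoxymethyl)-L-gulonate
Conditions: NaOH (1.05 equiv), THF–H2O, 0 °C → rt; evaporate, dry by toluene azeotrope
Reagents that add atoms: sodium hydroxide, [Na+].[OH-]
Why: Saponification of the γ-lactone: hydroxide adds to the carbonyl faster than it enolises it, the carboxylate cannot re-lactonise under base, and O4 becomes the only free hydroxyl. Any epimerisation at sugar C2 would be harmless, since that centre is enolised in step 9.

Step 4
Reactants: 7 sodium 5,6-O-isopropylidene-2,3-di-O-(methoxymethyl)-L-gulonate; 8 4-methoxybenzyl chloride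
Product: 9 4-methoxybenzyl 5,6-O-isopropylidene-4-O-(4-methoxybenzyl)-2,3-di-O-(methoxymethyl)-L-gulonate
Conditions: NaH (1.3 equiv), DMF, 0 °C; 8 (2.6 equiv), Bu4NI (cat.), 0 °C → rt
Reagents that add atoms: 4-methoxybenzyl chloride, COc1ccc(CCl)cc1
Why: Williamson etherification of the O4 alkoxide followed in the same pot by SN2 esterification of the carboxylate; the alkoxide is by far the better nucleophile, so the ester appears only after O4 is capped and cannot be attacked intramolecularly. The ester keeps sugar C1 at the acid level and serves as the acyl donor in step 5.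

Step 5
Reactants: 9 4-methoxybenzyl 5,6-O-isopropylidene-4-O-(4-methoxybenzyl)-2,3-di-O-(methoxymethyl)-L-gulonate
Product: 11 4-O-(4-methoxybenzyl)-2,3-di-O-(methoxymethyl)-L-gulono-1,5-lactone, via diol ester 10 (not isolated)
Conditions: AcOH–H2O (4:1), 40 °C; evaporate with toluene; PPTS (cat.), toluene, 60 °C
Reagents that add atoms: none
Why: Aqueous acetic acid hydrolyses the terminal acetonide but leaves the methoxymethyl and 4-methoxybenzyl ethers; acid-catalysed intramolecular transesterification then closes the lactone through O5, because O4 is etherified and O6 could only form a seven-membered ring. The lactone protects O5 and leaves O6 as the only free hydroxyl.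

Step 6
Reactants: 11 4-O-(4-methoxybenzyl)-2,3-di-O-(methoxymethyl)-L-gulono-1,5-lactone
Product: 12 4-O-(4-methoxybenzyl)-2,3-di-O-(methoxymethyl)-L-gulo-hexodialdono-1,5-lactone (the 6-aldehyde of 11)
Conditions: Dess–Martin periodinane (1.5 equiv), NaHCO3, CH2Cl2, 0 °C → rt; used crude at once
Reagents that add atoms: none
Why: Dess–Martin oxidation of the primary alcohol under buffered, non-basic conditions, so that sugar C5 (α to the new aldehyde and the centre that directs step 9) does not epimerise and the β-alkoxy group at C4 is not eliminated.

Step 7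
Reactants: 12 4-O-(4-methoxybenzyl)-2,3-di-O-(methoxymethyl)-L-gulo-hexodialdono-1,5-lactone; 13 2-(dichloromethyl)-4,4,5,5-tetramethyl-1,3,2-dioxaborolane
Product: 14 (E)-6,7-dideoxy-4-O-(4-methoxybenzyl)-2,3-di-O-(methoxymethyl)-7-(4,4,5,5-tetramethyl-1,3,2-dioxaborolan-2-yl)-L-gulo-hept-6-enono-1,5-lactone
Conditions: CrCl2 (8 equiv), LiI (4 equiv), 13 (2 equiv), THF, rt
Reagents that add atoms: 2-(dichloromethyl)-4,4,5,5-tetramethyl-1,3,2-dioxaborolane, ClC(Cl)B1OC(C)(C)C(C)(C)O1
Why: Takai–Utimoto olefination (boron variant of the Takai reaction): the geminal dichromium species from the dihalomethylboronate adds to the aldehyde and eliminates with boron anti to the carbon chain, giving the E alkenylboronate. The reagent is non-basic and organochromium species do not add to lactones, so sugar C5 and the lactone are preserved.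

Step 8
Reactants: 14 the E alkenylboronate lactone; 15 4-methoxybenzyl alcohol
Product: 16 (E)-6,7-dideoxy-4-O-(4-methoxybenzyl)-7-[(4-methoxybenzyl)oxy]-2,3-di-O-(methoxymethyl)-L-gulo-hept-6-enono-1,5-lactone
Conditions: Cu(OAc)2 (2 equiv), Et3N (4 equiv), 15 (excess), 4 Å molecular sieves, CH2Cl2, air, rt
Reagents that add atoms: 4-methoxybenzyl alcohol, COc1ccc(CO)cc1
Why: Chan–Lam-type oxidative C–O coupling of an alkenylboronate with an alcohol: transmetalation from boron to divalent copper, oxidation to a trivalent copper alkenyl alkoxide and reductive elimination, all with retention of alkene geometry, so the E boronate becomes the E enol ether. Room temperature and an amine base are mild enough for the lactone and for sugar C5.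

Step 9
Reactants: 16 the E enol ether lactone
Product: 19 1,6-bis(methoxymethoxy)-2,5-bis[(4-methoxybenzyl)oxy]cyclohex-3-ene-1-carboxylic acid (CO2H cis to O2 and O6 but trans to O5; ring configuration as in the target), via silyl ketene acetal 17 (not isolated), via trimethylsilyl ester 18 (not isolated)
Conditions: Me3SiCl–Et3N (1:1, 5 equiv), THF, −78 °C, then KN(SiMe3)2 (1.5 equiv, in toluene) added slowly; −78 °C → rt; toluene, 80 °C; 1 M aq. NaOH, THF, 0 °C; NaH2PO4 to pH 4
Reagents that add atoms: none
Why: Ireland–Claisen (ester enolate Claisen) rearrangement in its lactone form; the closest known reaction type is the silyl ketene acetal [3,3] shift of 6-alkenyl δ-lactones and of glycal esters to cyclohexene- and dihydropyran-carboxylic acids. KN(SiMe3)2 removes the proton at sugar C2 while Me3SiCl is already present, so the enolate is O-silylated to 17 before it can expel the β-methoxymethoxy group (E1cB). On warming, the array C1=C7–O–C4–C3=C2 of 17 reorganises suprafacially: C1–C2 forms as C4–O breaks, giving silyl ester 18 and, after hydrolysis, acid 19. The carbocycle C1–C2–C3=C4–C5–C6 is closed by this sigmatropic shift and not by a polar exo or endo cyclisation; because C1 and C4 are already joined by the two-atom tether C6–C5, the six-atom array is forced into a boat shaped like bicyclo[2.2.2]octane. C1 is set by chirality transfer from sugar C5: the new bond is delivered to the lactone face that carries the alkoxyvinyl group, which places C7 cis to O6 and trans to O5. C2 is set by the alkene geometry: in the boat the E enol ether oxygen points away from the C6–C5 tether toward the C7–O bridge, so O2 ends up cis to C7 and trans to O1, whereas a Z isomer would give the C2 epimer. The step needs O-silylation to outrun β-elimination (internal quench at −78 °C) and a concerted path instead of heterolysis of the allylic C4–O bond (the ketene acetal oxygen is a poor leaving group, Et3N scavenges acid, and the donor oxygen on the allyl terminus lowers the barrier of the shift). The configuration at sugar C2 is erased on enolisation and is irrelevant.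

Step 10
Reactants: 19 the cyclohexenecarboxylic acid; 20 iodomethane
Product: 21 methyl 1,6-bis(methoxymethoxy)-2,5-bis[(4-methoxybenzyl)oxy]cyclohex-3-ene-1-carboxylate
Conditions: 20 (3 equiv), K2CO3 (2 equiv), DMF, rt
Reagents that add atoms: iodomethane, CI
Why: SN2 alkylation of the carboxylate, which is insensitive to the hindrance at C1. The ester removes the free carboxyl that could trap the benzylic cation in step 11.

Step 11
Reactants: 21 the bis(4-methoxybenzyl) methyl ester
Product: 22 methyl 2,5-dihydroxy-1,6-bis(methoxymethoxy)cyclohex-3-ene-1-carboxylate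
Conditions: DDQ (2.5 equiv), CH2Cl2–pH 7 phosphate buffer (10:1), 0 °C → rt
Reagents that add atoms: none
Why: Oxidative cleavage of both 4-methoxybenzyl ethers: single-electron oxidation to benzylic oxocarbenium ions that the buffer water hydrolyses; methoxymethyl ethers, the ester and the electron-poor ring alkene are inert. No free hydroxyl is next to either ether, so no cyclic 4-methoxybenzylidene acetal can form.

Step 12
Reactants: 22 the diol methyl ester
Product: 23 1-(hydroxymethyl)-1,6-bis(methoxymethoxy)cyclohex-3-ene-2,5-diol (C7 alcohol; free O2, O5, O7)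
Conditions: LiAlH4 (3 equiv), THF, 0 °C → rt; Na2SO4·10H2O quench
Reagents that add atoms: none
Why: Hydride reduction of the hindered methyl ester to the primary alcohol C7; acetals, alkene and all stereocentres are unaffected.

Step 13
Reactants: 23 the triol; 24 benzoyl chloride
Product: 25 [2,5-bis(benzoyloxy)-1,6-bis(methoxymethoxy)cyclohex-3-en-1-yl]methyl benzoate
Conditions: 24 (4.5 equiv), pyridine, DMAP (cat.), CH2Cl2, 0 °C → rt
Reagents that add atoms: benzoyl chloride, O=C(Cl)c1ccccc1
Why: DMAP-catalysed acylation of the primary O7 and the two secondary allylic hydroxyls O2 and O5; O1 and O6 are blocked as acetals, so no regioselection is required.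

Step 14
Reactants: 25 the tribenzoate bis(methoxymethyl) ether
Product: 26 [(1R,2R,5R,6S)-2,5-bis(benzoyloxy)-1,6-dihydroxycyclohex-3-en-1-yl]methyl benzoate (target)
Conditions: Me2BBr (5 equiv), CH2Cl2, −78 °C; then THF–sat. aq. NaHCO3, 0 °C
Reagents that add atoms: none
Why: Lewis-acid cleavage of the two methoxymethyl acetals by the bromoborane through α-bromo ethers that hydrolyse on work-up. The low temperature and the absence of base leave the benzoates in place and suppress acyl migration to the freed O1 and O6.

## Compound list

1 | L-gulono-1,4-lactone | O=C1[C@@H](O)[C@@H](O)[C@@H]([C@@H](O)CO)O1 | starting material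
2 | 2-methoxypropene | COC(C)=C | starting material
3 | 5,6-O-isopropylidene-L-gulono-1,4-lactone | O=C1[C@@H](O)[C@@H](O)[C@@H]([C@@H]2COC(C)(C)O2)O1 | intermediate
4 | chloromethyl methyl ether | COCCl | starting material
5 | 5,6-O-isopropylidene-2,3-di-O-(methoxymethyl)-L-gulono-1,4-lactone | O=C1[C@@H](OCOC)[C@@H](OCOC)[C@@H]([C@@H]2COC(C)(C)O2)O1 | intermediate
6 | sodium hydroxide | [Na+].[OH-] | starting material
7 | sodium 5,6-O-isopropylidene-2,3-di-O-(methoxymethyl)-L-gulonate | [Na+].[O-]C(=O)[C@@H](OCOC)[C@@H](OCOC)[C@H](O)[C@@H]1COC(C)(C)O1 | intermediate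
8 | 4-methoxybenzyl chloride | COc1ccc(CCl)cc1 | starting material
9 | 4-methoxybenzyl 5,6-O-isopropylidene-4-O-(4-methoxybenzyl)-2,3-di-O-(methoxymethyl)-L-gulonate | COc1ccc(COC(=O)[C@@H](OCOC)[C@@H](OCOC)[C@H](OCc2ccc(OC)cc2)[C@@H]2COC(C)(C)O2)cc1 | intermediate
10 | 4-methoxybenzyl 4-O-(4-methoxybenzyl)-2,3-di-O-(methoxymethyl)-L-gulonate (5,6-diol) | COc1ccc(COC(=O)[C@@H](OCOC)[C@@H](OCOC)[C@H](OCc2ccc(OC)cc2)[C@@H](O)CO)cc1 | intermediate
11 | 4-O-(4-methoxybenzyl)-2,3-di-O-(methoxymethyl)-L-gulono-1,5-lactone | O=C1[C@@H](OCOC)[C@@H](OCOC)[C@H](OCc2ccc(OC)cc2)[C@H](CO)O1 | intermediate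
12 | 4-O-(4-methoxybenzyl)-2,3-di-O-(methoxymethyl)-L-gulo-hexodialdono-1,5-lactone | O=C1[C@@H](OCOC)[C@@H](OCOC)[C@H](OCc2ccc(OC)cc2)[C@H](C=O)O1 | intermediate
13 | 2-(dichloromethyl)-4,4,5,5-tetramethyl-1,3,2-dioxaborolane | ClC(Cl)B1OC(C)(C)C(C)(C)O1 | starting material
14 | (E)-6,7-dideoxy-4-O-(4-methoxybenzyl)-2,3-di-O-(methoxymethyl)-7-(4,4,5,5-tetramethyl-1,3,2-dioxaborolan-2-yl)-L-gulo-hept-6-enono-1,5-lactone | O=C1[C@@H](OCOC)[C@@H](OCOC)[C@H](OCc2ccc(OC)cc2)[C@H](/C=C/B2OC(C)(C)C(C)(C)O2)O1 | intermediate
15 | 4-methoxybenzyl alcohol | COc1ccc(CO)cc1 | starting material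
16 | (E)-6,7-dideoxy-4-O-(4-methoxybenzyl)-7-[(4-methoxybenzyl)oxy]-2,3-di-O-(methoxymethyl)-L-gulo-hept-6-enono-1,5-lactone | O=C1[C@@H](OCOC)[C@@H](OCOC)[C@H](OCc2ccc(OC)cc2)[C@H](/C=C/OCc2ccc(OC)cc2)O1 | intermediate
17 | trimethylsilyl ketene acetal of 16 (C1=C2 enol silyl ether, sugar numbering) | C[Si](C)(C)OC1=C(OCOC)[C@@H](OCOC)[C@H](OCc2ccc(OC)cc2)[C@H](/C=C/OCc2ccc(OC)cc2)O1 | intermediate
18 | trimethylsilyl ester of 19 | C[Si](C)(C)OC(=O)[C@]1(OCOC)[C@H](OCc2ccc(OC)cc2)C=C[C@@H](OCc2ccc(OC)cc2)[C@@H]1OCOC | intermediate
19 | 1,6-bis(methoxymethoxy)-2,5-bis[(4-methoxybenzyl)oxy]cyclohex-3-ene-1-carboxylic acid (CO2H cis to O2 and O6) | OC(=O)[C@]1(OCOC)[C@H](OCc2ccc(OC)cc2)C=C[C@@H](OCc2ccc(OC)cc2)[C@@H]1OCOC | intermediate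
20 | iodomethane | CI | starting material
21 | methyl ester of 19 | COC(=O)[C@]1(OCOC)[C@H](OCc2ccc(OC)cc2)C=C[C@@H](OCc2ccc(OC)cc2)[C@@H]1OCOC | intermediate
22 | methyl 2,5-dihydroxy-1,6-bis(methoxymethoxy)cyclohex-3-ene-1-carboxylate | COC(=O)[C@]1(OCOC)[C@H](O)C=C[C@@H](O)[C@@H]1OCOC | intermediate
23 | 1-(hydroxymethyl)-1,6-bis(methoxymethoxy)cyclohex-3-ene-2,5-diol | OC[C@]1(OCOC)[C@H](O)C=C[C@@H](O)[C@@H]1OCOC | intermediate
24 | benzoyl chloride | O=C(Cl)c1ccccc1 | starting material
25 | [2,5-bis(benzoyloxy)-1,6-bis(methoxymethoxy)cyclohex-3-en-1-yl]methyl benzoate | O=C(OC[C@]1(OCOC)[C@H](OC(=O)c2ccccc2)C=C[C@@H](OC(=O)c2ccccc2)[C@@H]1OCOC)c1ccccc1 | intermediate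
26 | [(1R,2R,5R,6S)-2,5-bis(benzoyloxy)-1,6-dihydroxycyclohex-3-en-1-yl]methyl benzoate | O=C(OC[C@]1(O)[C@H](OC(=O)c2ccccc2)C=C[C@@H](OC(=O)c2ccccc2)[C@@H]1O)c1ccccc1 | target

Total step count: 14. Longest linear sequence: 14 steps (1 to 26; the route is fully linear).

## Least certain steps

Step 9 (key step). Ketene acetal 17 may not reach the boat transition state intact. The enolate could lose the β-methoxymethoxy group before it is silylated. Alternatively the allylic C4–O bond, activated by the enol ether oxygen (the substrate is a vinylogous acylal), could ionise on heating, which would lead to non-stereospecific recombination or decomposition. The fallback sets out from alkenylboronate 14 and postpones the C2–O bond until after the rearrangement. With boron in place of oxygen on the allyl terminus the C4–O bond is an ordinary allylic ester bond, so the same internal-quench silylation can be followed by heating to 110 °C. The Ireland–Claisen shift then gives allylboronate acid F1, with boron in the E-derived position cis to C7. Oxidation of the C–B bond with NaBO3·4H2O in THF–water, which retains configuration at carbon and does not transpose the allyl system, gives hydroxy acid F2. MeI with K2CO3 gives methyl ester F3, and DDQ removal of its single 4-methoxybenzyl ether rejoins the route at 22.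

Step 8. The benzylic alcohol, with amine and copper present, may open the δ-lactone by transesterification. Protodeboronation may also outrun C–O coupling. The fallback sets out from diol ester 10, obtained by stopping step 5 before the PPTS stage, and makes the enol ether before the lactone exists. Et3SiCl with imidazole gives bis-silyl ether F4. Swern conditions oxidise the primary silyl ether directly to aldehyde F5 and leave the secondary one. CrCl2 with CHI3 (Takai olefination) gives E vinyl iodide F6. An Ullmann-type coupling with 15 (CuI cat., 3,4,7,8-tetramethyl-1,10-phenanthroline, Cs2CO3, toluene, 80 °C) then gives E enol ether F7 with retention; ester exchange with the alkoxide is degenerate because the ester is already a 4-methoxybenzyl ester. Bu4NF buffered with AcOH removes the silyl group, and O5 closes onto the ester to return to 16.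

Step 4. If some carboxylate is esterified while free O4 alkoxide remains, the alkoxide re-closes the γ-lactone. Residual strong base may also cause β-elimination from the product ester. The fallback sets out from lactone 5 and avoids any alkoxide. Aminolysis with MeNH(OMe)·HCl and iPrMgCl opens the lactone to hydroxy amide F8. O4 is etherified under acid catalysis with 4-methoxybenzyl trichloroacetimidate (cat. camphorsulfonic acid) to give amide F9. Aqueous AcOH at 50 °C then removes the acetonide, O5 displaces the hydroxylamine, and the sequence comes back at lactone 11.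

Step 14. Acyl migration from O5, O2 or O7 to the newly freed hydroxyls may occur. An intermediate bromomethyl ether may be captured by a neighbouring oxygen to form a cyclic methylene acetal. The Lewis acid may also ionise an allylic benzoate. The fallback sets out from 21 and removes the methoxymethyl groups before any benzoate is present. HCl in methanol gives diol ester F10. Et3SiOTf with 2,6-lutidine at −78 °C silylates the secondary O6 in preference to the tertiary O1, giving silyl ether F11. DDQ gives triol ester F12, LiAlH4 gives tetrol F13, and benzoyl chloride with pyridine acylates O7, O2 and O5 but not the tertiary O1, giving tribenzoate F14. HF·pyridine in THF then removes the silyl group under acidic, migration-free conditions and arrives at 26.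

## Further compounds

F1 | step 9 | 1,6-bis(methoxymethoxy)-5-[(4-methoxybenzyl)oxy]-2-(4,4,5,5-tetramethyl-1,3,2-dioxaborolan-2-yl)cyclohex-3-ene-1-carboxylic acid (boron cis to CO2H) | OC(=O)[C@]1(OCOC)[C@H](B2OC(C)(C)C(C)(C)O2)C=C[C@@H](OCc2ccc(OC)cc2)[C@@H]1OCOC
F2 | step 9 | 2-hydroxy-1,6-bis(methoxymethoxy)-5-[(4-methoxybenzyl)oxy]cyclohex-3-ene-1-carboxylic acid | OC(=O)[C@]1(OCOC)[C@H](O)C=C[C@@H](OCc2ccc(OC)cc2)[C@@H]1OCOC
F3 | step 9 | methyl 2-hydroxy-1,6-bis(methoxymethoxy)-5-[(4-methoxybenzyl)oxy]cyclohex-3-ene-1-carboxylate | COC(=O)[C@]1(OCOC)[C@H](O)C=C[C@@H](OCc2ccc(OC)cc2)[C@@H]1OCOC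
F4 | step 8 | 4-methoxybenzyl 4-O-(4-methoxybenzyl)-2,3-di-O-(methoxymethyl)-5,6-bis-O-(triethylsilyl)-L-gulonate | COc1ccc(COC(=O)[C@@H](OCOC)[C@@H](OCOC)[C@H](OCc2ccc(OC)cc2)[C@@H](O[Si](CC)(CC)CC)CO[Si](CC)(CC)CC)cc1
F5 | step 8 | 4-methoxybenzyl 4-O-(4-methoxybenzyl)-2,3-di-O-(methoxymethyl)-5-O-(triethylsilyl)-L-gulonate oxidised at C6 to the aldehyde | COc1ccc(COC(=O)[C@@H](OCOC)[C@@H](OCOC)[C@H](OCc2ccc(OC)cc2)[C@@H](O[Si](CC)(CC)CC)C=O)cc1
F6 | step 8 | 4-methoxybenzyl (E)-6,7-dideoxy-7-iodo-4-O-(4-methoxybenzyl)-2,3-di-O-(methoxymethyl)-5-O-(triethylsilyl)-L-gulo-hept-6-enonate | COc1ccc(COC(=O)[C@@H](OCOC)[C@@H](OCOC)[C@H](OCc2ccc(OC)cc2)[C@@H](O[Si](CC)(CC)CC)/C=C/I)cc1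
F7 | step 8 | 4-methoxybenzyl (E)-6,7-dideoxy-4-O-(4-methoxybenzyl)-7-[(4-methoxybenzyl)oxy]-2,3-di-O-(methoxymethyl)-5-O-(triethylsilyl)-L-gulo-hept-6-enonate | COc1ccc(COC(=O)[C@@H](OCOC)[C@@H](OCOC)[C@H](OCc2ccc(OC)cc2)[C@@H](O[Si](CC)(CC)CC)/C=C/OCc2ccc(OC)cc2)cc1
F8 | step 4 | N-methoxy-N-methyl-5,6-O-isopropylidene-2,3-di-O-(methoxymethyl)-L-gulonamide | CON(C)C(=O)[C@@H](OCOC)[C@@H](OCOC)[C@H](O)[C@@H]1COC(C)(C)O1
F9 | step 4 | N-methoxy-N-methyl-5,6-O-isopropylidene-4-O-(4-methoxybenzyl)-2,3-di-O-(methoxymethyl)-L-gulonamide | CON(C)C(=O)[C@@H](OCOC)[C@@H](OCOC)[C@H](OCc1ccc(OC)cc1)[C@@H]1COC(C)(C)O1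
F10 | step 14 | methyl 1,6-dihydroxy-2,5-bis[(4-methoxybenzyl)oxy]cyclohex-3-ene-1-carboxylate | COC(=O)[C@]1(O)[C@H](OCc2ccc(OC)cc2)C=C[C@@H](OCc2ccc(OC)cc2)[C@@H]1O
F11 | step 14 | methyl 1-hydroxy-2,5-bis[(4-methoxybenzyl)oxy]-6-(triethylsilyloxy)cyclohex-3-ene-1-carboxylate | COC(=O)[C@]1(O)[C@H](OCc2ccc(OC)cc2)C=C[C@@H](OCc2ccc(OC)cc2)[C@@H]1O[Si](CC)(CC)CC
F12 | step 14 | methyl 1,2,5-trihydroxy-6-(triethylsilyloxy)cyclohex-3-ene-1-carboxylate | COC(=O)[C@]1(O)[C@H](O)C=C[C@@H](O)[C@@H]1O[Si](CC)(CC)CC
F13 | step 14 | 1-(hydroxymethyl)-6-(triethylsilyloxy)cyclohex-3-ene-1,2,5-triol | OC[C@]1(O)[C@H](O)C=C[C@@H](O)[C@@H]1O[Si](CC)(CC)CC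
F14 | step 14 | [2,5-bis(benzoyloxy)-1-hydroxy-6-(triethylsilyloxy)cyclohex-3-en-1-yl]methyl benzoate | O=C(OC[C@]1(O)[C@H](OC(=O)c2ccccc2)C=C[C@@H](OC(=O)c2ccccc2)[C@@H]1O[Si](CC)(CC)CC)c1ccccc1
A1 | alternative 1 | [1-(triethylsilyloxy)cyclohexa-2,5-dien-1-yl]methanol | OCC1(O[Si](CC)(CC)CC)C=CCC=C1
A2 | alternative 1 | vanadium oxytriisopropoxide, VO(OiPr)3 | CC(C)O[V](=O)(OC(C)C)OC(C)C
A3 | alternative 1 | tert-butyl hydroperoxide | CC(C)(C)OO
A4 | alternative 1 | 5,6-epoxide of A1 with the oxirane syn to the hydroxymethyl group | OC[C@]1(O[Si](CC)(CC)CC)C=CC[C@@H]2O[C@H]12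
A5 | alternative 2 | acyclic Z iodoalkene aldehyde (C5 aldehyde, O6 triethylsilyl ether, free O1, benzoates on O2 and O7) | O=C[C@H](O[Si](CC)(CC)CC)[C@](O)(COC(=O)c1ccccc1)[C@H](OC(=O)c1ccccc1)/C=C\I
A6 | alternative 2 | chromium dichloride, CrCl2 | [Cr+2].[Cl-].[Cl-]
A7 | alternative 2 | nickel dichloride, NiCl2 | [Ni+2].[Cl-].[Cl-]
A8 | alternative 2 | cyclohexenol with free C5 hydroxyl, O6 triethylsilyl ether and benzoates on O2 and O7 | O[C@@]1(COC(=O)c2ccccc2)[C@H](OC(=O)c2ccccc2)C=C[C@@H](O)[C@@H]1O[Si](CC)(CC)CC
A9 | alternative 3 | cyclitol-derived C1 ketone, bis-acetonide mono-4-methoxybenzyl ether | O=C1[C@@H]2OC(C)(C)O[C@@H]2[C@H]2OC(C)(C)O[C@H]2[C@@H]1OCc1ccc(OC)cc1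
A10 | alternative 3 | dimethylsulfonium methylide | C[S+](C)[CH2-]
A11 | alternative 3 | spiro-epoxide at C1 (C7 axial) | C1O[C@]12[C@@H]3OC(C)(C)O[C@@H]3[C@H]3OC(C)(C)O[C@H]3[C@@H]2OCc2ccc(OC)cc2
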